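## Retrosynthetic overview

1. Monocyclic half: ring A of (−)-sclareol (1) is kept and ring B is excised. The side chain is trimmed to hydroxy ketone 2, a Norrish II cleavage gives exocyclic alkene 3, oxidative excision of C9/C11 gives seco keto acid 4, and photochemical decarboxylative desaturation gives (S)-γ-dihydroionone (5). Sclareol C5 becomes the lone monocycle stereocentre.
2. 5 ⇒ terminal alkyne 6 ⇒ (E)-alkenyl iodide 7; Zr-carboalumination fixes the trisubstituted E-alkene.
3. Bicyclic half: (+)-sclareolide (8) ⇒ diol 9, with all four decalin stereocentres bought.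
4. Key disconnection of ambrein (10): the C12–C13 C(sp3)–C(sp2) bond, made last by a visible-light Ni/photoredox deoxygenative alkenylation of 9 with 7.
5. No ring is constructed: the decalin is bought intact and the monocycle is unveiled by ring-B excision.

Assumption: (−)-sclareol and (+)-sclareolide are taken as inexpensive commercial clary-sage feedstocks; every other reagent and catalyst is achiral.

## Route

**Step 1**
Reactants: 1, (−)-sclareol [(13R)-labd-14-ene-8α,13-diol]
Product: 2, 8α-hydroxy-14,15-dinorlabdan-13-one
Conditions: OsO4 (1 mol%), NaIO4 (4 equiv), THF/H2O, 45 °C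
Reagents that add atoms: none (the ketone oxygen is the original C13–OH oxygen; C14 and C15 are lost)
Why: Lemieux–Johnson dihydroxylation followed by double Malaprade cleavage of the resulting 13,14,15-triol gives the methyl ketone; no stereocentre of the decalin is touched.

**Step 2**
Reactants: 2, 8α-hydroxy-14,15-dinorlabdan-13-one
Product: 3, drim-9(11)-en-8α-ol [(2R,4aS,8aS)-2,5,5,8a-tetramethyl-1-methylidenedecahydronaphthalen-2-ol]
Conditions: hν (medium-pressure Hg lamp, Pyrex, λ > 290 nm), degassed hexane, rt
Reagents that add atoms: none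
Why: Norrish type II fragmentation: the excited C13 carbonyl abstracts its only γ-hydrogen (tertiary C9–H) and the 1,4-biradical cleaves C11–C12 to give the 9(11)-exocyclic alkene plus acetone; C5, C8 and C10 are unaffected.

**Step 3**
Reactants: 3, drim-9(11)-en-8α-ol
Product: 4, (1S,2S)-1,3,3-trimethyl-2-(3-oxobutyl)cyclohexane-1-carboxylic acid (8-oxo-11-nor-8,9-secodriman-9-oic acid)
Conditions: RuCl3·xH2O (5 mol%), NaIO4 (6 equiv), CCl4/MeCN/H2O, rt
Reagents that add atoms: sodium periodate, [Na+].[O-]I(=O)(=O)=O (oxygen, relayed through RuO4); water, O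
Why: Sharpless RuO4 alkene cleavage gives the C9 ketone (C11 lost as CO2), and the resulting tertiary α-ketol undergoes in-situ Malaprade-type C8–C9 cleavage, leaving C8 as the methyl ketone (original 8-OH oxygen) and C9 as the CO2H on quaternary C10; C5 and C10 keep their sclareol configuration.

**Step 4**
Reactants: 4, seco keto acid
Product: 5, (S)-γ-dihydroionone [4-[(1S)-2,2-dimethyl-6-methylidenecyclohexyl]butan-2-one]
Conditions: 9-mesitylacridine (10 mol%), Co(dmgH)2(py)Cl (5 mol%), CH2Cl2/MeCN, 400 nm LEDs, rt (−CO2, −H2)
Reagents that add atoms: none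
Why: Acridine/cobaloxime photocatalytic dehydrodecarboxylation: PCET decarboxylation gives the tertiary C10 radical and the bulky Co(II) centre removes the most accessible β-hydrogen (CH3) under kinetic control to give the exocyclic methylene; the adjacent C–H stereocentre (old C5) is not involved and is now the (S)-centre of the monocycle.

**Step 5**
Reactants: 5, (S)-γ-dihydroionone
Product: 6, (2S)-2-(but-3-yn-1-yl)-1,1-dimethyl-3-methylidenecyclohexane
Conditions: LDA, THF, −78 °C; ClP(O)(OEt)2, −78 °C → rt; then LDA (2.3 equiv), −78 °C → rt
Reagents that add atoms: none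
Why: Negishi methyl ketone → terminal alkyne conversion via the kinetic enol phosphate and base-induced elimination; the allylic stereocentre is not acidic enough to be affected.

**Step 6**
Reactants: 6, terminal alkyne
Product: 7, (2S)-2-[(3E)-4-iodo-3-methylbut-3-en-1-yl]-1,1-dimethyl-3-methylidenecyclohexane
Conditions: Me3Al (3 equiv), Cp2ZrCl2 (20 mol%), H2O (1.5 equiv), CH2Cl2, −25 °C; then I2, THF, −30 → 0 °C
Reagents that add atoms: trimethylaluminium, C[Al](C)C (CH3); iodine, II (I)
Why: Negishi Zr-catalysed syn-carboalumination (Me to the internal carbon, Al to the terminus) followed by stereoretentive iodinolysis gives the (E)-2-methyl-1-iodoalkene; the 1,1-disubstituted exocyclic alkene is inert under these conditions.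

**Step 7**
Reactants: 8, (+)-sclareolide [(3aR,5aS,9aS,9bR)]
Product: 9, ambradiol [(1R,2R,4aS,8aS)-1-(2-hydroxyethyl)-2,5,5,8a-tetramethyldecahydronaphthalen-2-ol]
Conditions: LiAlH4, THF, 0 °C → rt
Reagents that add atoms: none
Why: Hydride reduction of the γ-lactone to the 8α,12-diol; all four stereocentres (C5, C8, C9, C10) are carried through unchanged.

**Step 8**
Reactants: 9, ambradiol (1.5 equiv); 7, (E)-alkenyl iodide (1.0 equiv)
Product: 10, (+)-ambrein
Conditions: 9, 5,7-di-tert-butyl-3-phenylbenzoxazolium BF4 (1.4 equiv), pyridine, MTBE, rt, 15 min; then 7, NiBr2·dtbbpy (10 mol%), Ir(ppy)2(dtbbpy)PF6 (1.5 mol%), quinuclidine (1.75 equiv), DMA/MTBE, 450 nm LEDs, rt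
Reagents that add atoms: none
Why: Proposed new method: NHC-mediated deoxygenative Ni/photoredox C(sp3)–C(sp2) coupling, established for aryl halides, is extended here to an unactivated trisubstituted (E)-alkenyl iodide and an unprotected 1,4-diol. The primary OH of 9 condenses selectively with the benzoxazolium salt (the tertiary 8-OH is too hindered); photo-oxidation of the adduct, deprotonation by quinuclidine and β-scission (driven by benzoxazolone formation) release the C12 primary radical; Ni(0) adds oxidatively to 7 with retention, captures the radical and reductively eliminates the C12–C13 bond. The E-geometry is retained and no stereocentre is touched, and because the activated oxygen is not a leaving group, the usual cyclisation of activated 9 to Ambrox is avoided. Closest known reactions: deoxygenative arylation of NHC-activated alcohols and Ni/photoredox alkyl-radical/vinyl-halide coupling (decarboxylative alkenylation).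

## Compound list

1 | (−)-sclareol, (13R)-labd-14-ene-8α,13-diol | C=C[C@](C)(O)CC[C@@H]1[C@@]2(C)CCCC(C)(C)[C@@H]2CC[C@@]1(C)O | starting material
2 | 8α-hydroxy-14,15-dinorlabdan-13-one | CC(=O)CC[C@@H]1[C@@]2(C)CCCC(C)(C)[C@@H]2CC[C@@]1(C)O | intermediate
3 | drim-9(11)-en-8α-ol | C=C1[C@@]2(C)CCCC(C)(C)[C@@H]2CC[C@@]1(C)O | intermediate
4 | (1S,2S)-1,3,3-trimethyl-2-(3-oxobutyl)cyclohexane-1-carboxylic acid | OC(=O)[C@@]1(C)CCCC(C)(C)[C@@H]1CCC(C)=O | intermediate
5 | (S)-γ-dihydroionone | C=C1CCCC(C)(C)[C@@H]1CCC(C)=O | intermediate
6 | (2S)-2-(but-3-yn-1-yl)-1,1-dimethyl-3-methylidenecyclohexane | C=C1CCCC(C)(C)[C@@H]1CCC#C | intermediate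
7 | (2S)-2-[(3E)-4-iodo-3-methylbut-3-en-1-yl]-1,1-dimethyl-3-methylidenecyclohexane | C=C1CCCC(C)(C)[C@@H]1CC/C(C)=C/I | intermediate
8 | (+)-sclareolide | O=C1C[C@@H]2[C@@]3(C)CCCC(C)(C)[C@@H]3CC[C@@]2(C)O1 | starting material
9 | ambradiol (8α,12-dihydroxy-13,14,15,16-tetranorlabdane) | OCC[C@@H]1[C@@]2(C)CCCC(C)(C)[C@@H]2CC[C@@]1(C)O | intermediate
10 | (+)-ambrein | C=C1CCCC(C)(C)[C@@H]1CC/C(C)=C/CC[C@@H]1[C@@]2(C)CCCC(C)(C)[C@@H]2CC[C@@]1(C)O | target

## Summary

Total steps: 8.
Longest linear sequence: 7 (steps 1–6, then 8).

Three steps most likely to fail: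

1. **Step 8 (proposed new coupling).** Risks: sluggish engagement of the hindered alkenyl iodide, β-hydride elimination at Ni, partial E/Z erosion, or activation of the tertiary OH. Fallback (known chemistry): acetylate the 8-OH of ketone 2 and run a haloform reaction to 8α-acetoxy-14,15,16-trinorlabdan-13-oic acid. Convert this to its N-hydroxyphthalimide ester and carry out Ni-catalysed decarboxylative alkenylation with the alkenylzinc derived from 7 (t-BuLi, then ZnCl2). Finish with LiAlH4 removal of the acetate to give 10.

2. **Step 4 (exo versus endo alkene).** Risk: the cobaloxime hydrogen abstraction gives too much ring-endocyclic isomer (α/β-type alkenes, the latter destroying the stereocentre). Fallback: ketalise the ketone of 4, then Curtius rearrangement (DPPA), reduction to the N-methylamine (LiAlH4) and methylation to the tertiary amine. Oxidise to the N-oxide and carry out Cope elimination, whose syn-elimination strongly favours the exocyclic methylene in 1-methylcyclohexyl systems; then deketalise to 5.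

3. **Step 3 (one-pot double cleavage).** Risk: the hindered α-ketol (C9 ketone flanked by two quaternary carbons) may stall or over-oxidise. Fallback: ozonolysis of 3 with NaBH4 work-up to the 8α,9-diol, NaIO4 glycol cleavage to the keto aldehyde, then Pinnick oxidation to 4.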